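**Retrosynthetic overview**
1. The target comes from enol β-keto ester 9 by C2-methylation, dealkoxycarbonylation and O-deacetylation; C2 settles by enolisation into its stable configuration (2-Me trans to 3-Me).
2. Key disconnection, aryl–C4: 9 comes from the ring-fused donor–acceptor cyclopropane 7 (a cyclopropa[a]indenone ester) and guaiacol acetate 8, by strain-release SN2 arylation with inversion and ring enlargement (five-membered ring + cyclopropane → six-membered ring).
3. Enabling feature: in the tetralone ring, C2 (α to the C1 ketone, acceptor) and C4 (benzylic, para to the 7-OMe through C4a, donor) stand 1,3 across C3. A C2–C4 bond can therefore be drawn as a latent, polarised cyclopropane bond with C3 and its methyl as apex; an ester on C2 serves as a temporary second acceptor.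
4. 7 comes from Rh-carbenoid intramolecular cyclopropanation of the (Z)-propenyl aryl diazo keto ester 6 (Z-alkene gives the endo methyl; the catalyst gives the absolute configuration). 6 comes from acid 1 by Suzuki coupling, Masamune homologation and diazo transfer.
5. Ring order: aromatic ring A is bought; cyclopentanone and cyclopropane close together in step 4; the six-membered ring forms by enlargement in step 5; the pendant arene enters intact.

Key step: step 5

Assumption: the tert-leucinate catalyst in step 4 is taken as whichever antipode a pilot run shows to give the drawn enantiomer of 7. The β-keto ester 9 is drawn as its enol tautomer.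

**Step 1**
Reactants: 1 2-bromo-4,5-dimethoxybenzoic acid; 2 (Z)-prop-1-en-1-ylboronic acid
Product: 3 4,5-dimethoxy-2-[(Z)-prop-1-en-1-yl]benzoic acid
Conditions: Pd(dppf)Cl2·CH2Cl2 (3 mol%), K2CO3 (3.5 equiv), 1,4-dioxane/H2O 4:1, 80 °C; then 1 M HCl
Reagents that add atoms: none
Why: Suzuki–Miyaura coupling, in which transmetalation and reductive elimination retain the alkene geometry, so the Z configuration of 2 should be carried into 3.

**Step 2**
Reactants: 3 4,5-dimethoxy-2-[(Z)-prop-1-en-1-yl]benzoic acid
Product: 5 methyl 3-{4,5-dimethoxy-2-[(Z)-prop-1-en-1-yl]phenyl}-3-oxopropanoate, via acyl imidazolide 4 (not isolated)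
Conditions: CDI (1.2 equiv), THF, rt; then KO2CCH2CO2Me (1.5 equiv), MgCl2 (1.5 equiv), Et3N (2 equiv), THF, rt → 45 °C; 1 M HCl
Reagents that add atoms: 1,1'-carbonyldiimidazole, O=C(n1ccnc1)n1ccnc1 (its imidazole stays only in 4); potassium methyl malonate, COC(=O)CC(=O)[O-].[K+]
Why: Masamune–Brooks decarboxylative Claisen homologation, in which the magnesium enolate of the malonate half-ester is C-acylated by the imidazolide with loss of CO2 under near-neutral conditions that leave the Z-alkene untouched.

**Step 3**
Reactants: 5 methyl 3-{4,5-dimethoxy-2-[(Z)-prop-1-en-1-yl]phenyl}-3-oxopropanoate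
Product: 6 methyl 2-diazo-3-{4,5-dimethoxy-2-[(Z)-prop-1-en-1-yl]phenyl}-3-oxopropanoate
Conditions: 4-acetamidobenzenesulfonyl azide (1.2 equiv), Et3N (1.5 equiv), MeCN, 0 °C → rt
Reagents that add atoms: 4-acetamidobenzenesulfonyl azide, CC(=O)Nc1ccc(cc1)S(=O)(=O)N=[N+]=[N-]
Why: Regitz diazo transfer to the active methylene group of a β-keto ester.

**Step 4**
Reactants: 6 methyl 2-diazo-3-{4,5-dimethoxy-2-[(Z)-prop-1-en-1-yl]phenyl}-3-oxopropanoate
Product: 7 methyl (1R,1aR,6aS)-3,4-dimethoxy-1-methyl-6-oxo-1,1a-dihydrocyclopropa[a]indene-6a(6H)-carboxylate (1-methyl endo, i.e. cis to the aryl carbon and to the ketone carbon on the cyclopropane)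
Conditions: Rh2(TCPTTL)4 (1 mol%) of the enantiomeric series that gives (1R,1aR,6aS)-7, CH2Cl2, slow addition of 6, 0 °C → rt
Reagents that add atoms: none
Why: Rh(II)-carbenoid intramolecular cyclopropanation (known for α-diazo-β-keto esters, the tert-leucinate catalyst class being established for aryl-keto diazo esters): the concerted, stereospecific addition turns the Z-alkene into the endo-1-methyl group, the short tether enforces cis-fusion at C1a/C6a, and the chiral catalyst selects the alkene face and with it the absolute configuration of all three centres.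

**Step 5**
Reactants: 7 methyl (1R,1aR,6aS)-3,4-dimethoxy-1-methyl-6-oxo-1,1a-dihydrocyclopropa[a]indene-6a(6H)-carboxylate; 8 2-methoxyphenyl acetate (guaiacol acetate)
Product: 9 methyl (3R,4R)-4-(3-acetoxy-4-methoxyphenyl)-1-hydroxy-6,7-dimethoxy-3-methyl-3,4-dihydronaphthalene-2-carboxylate
Conditions: Sc(OTf)3 (10 mol%), 8 (5 equiv), ClCH2CH2Cl, 0 → 40 °C
Reagents that add atoms: none
Why: Proposed new method: Sc(III) chelates the β-keto ester of 7 and polarises the ring-fusion bond C6a–C1a, the one cyclopropane bond that lies between the acceptor carbon and the benzylic carbon activated by the para-methoxy group, and the carbon of 8 para to its methoxy group attacks C1a from the side opposite to C6a (SN2-like Friedel–Crafts homo-Michael addition), after which the scandium enolate is protonated to the enol ester 9. The closest known reaction type is the Lewis-acid-catalysed Friedel–Crafts ring opening of 2-arylcyclopropane-1,1-dicarbonyl compounds by electron-rich arenes, which runs with inversion at the benzylic carbon; its use on a ring-fused cyclopropane with cleavage of the fusion bond is the new element. No ring is closed: the six-membered ring arises by ring enlargement, since breaking the bond shared by the cyclopentanone and the cyclopropane leaves the former apex carbon as a ring member between C2 and C4 of the tetralone (C6a, C1 and C1a of 7 become C2, C3 and C4). C4 is set by inversion at C1a under control of the cyclopropane configuration, and because the apex methyl group is endo the aryl group ends up cis to the 3-methyl group, while C3 is carried over unchanged. The step needs three selectivities: cleavage of the fusion bond and not of a bond to the apex (only C1a can stabilise positive charge), attack of 8 para to OMe (the O-acetyl group switches off the position para to the phenol oxygen), and substitution ahead of free ionisation, which would lead by loss of H-3 to the aromatic naphthol or to the 3,4-trans isomer. The last is secured by the mild chelating Lewis acid, the non-ionising solvent, the excess of 8 and the ring fusion, which holds the aryl π system nearly orthogonal to the breaking bond and so retards unassisted ionisation.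

**Step 6**
Reactants: 9 methyl (3R,4R)-4-(3-acetoxy-4-methoxyphenyl)-1-hydroxy-6,7-dimethoxy-3-methyl-3,4-dihydronaphthalene-2-carboxylate
Product: 10 methyl (2R,3R,4R)-4-(3-acetoxy-4-methoxyphenyl)-6,7-dimethoxy-2,3-dimethyl-1-oxo-1,2,3,4-tetrahydronaphthalene-2-carboxylate (expected major C2 epimer; both epimers converge in step 7)
Conditions: NaH (1.1 equiv), THF, 0 °C; MeI (3 equiv), 0 °C → rt
Reagents that add atoms: iodomethane, CI
Why: C-alkylation of the sodium enolate of a cyclic β-keto ester under non-nucleophilic conditions that spare the aryl acetate, the methyl group being expected to enter anti to the pseudoaxial 4-aryl group, although the C2 configuration is erased in step 7.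

**Step 7**
Reactants: 10 methyl (2R,3R,4R)-4-(3-acetoxy-4-methoxyphenyl)-6,7-dimethoxy-2,3-dimethyl-1-oxo-1,2,3,4-tetrahydronaphthalene-2-carboxylate
Product: 12 (2S,3R,4R)-4-(3-hydroxy-4-methoxyphenyl)-6,7-dimethoxy-2,3-dimethyl-3,4-dihydronaphthalen-1(2H)-one (target), via O-acetyl ketone 11 (not isolated)
Conditions: LiCl (3 equiv), H2O (2 equiv), DMSO, 150 °C, N2 sweep; cool; then K2CO3 (1.5 equiv), MeOH, rt
Reagents that add atoms: none
Why: Krapcho dealkoxycarbonylation (chloride SN2 at the ester methyl, loss of CO2, protonation of the enolate) followed by base-catalysed methanolysis of the aryl acetate; C2 is set under equilibrating conditions to the stable epimer with 2-Me equatorial and trans to 3-Me (the cis epimer would place 2-Me 1,3-diaxial to the pseudoaxial 4-aryl group), while C3 and C4 cannot enolise and stay as set.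

**Compound list**
1 | 2-bromo-4,5-dimethoxybenzoic acid | COc1cc(Br)c(cc1OC)C(O)=O | starting material
2 | (Z)-prop-1-en-1-ylboronic acid | C/C=C\B(O)O | starting material
3 | 4,5-dimethoxy-2-[(Z)-prop-1-en-1-yl]benzoic acid | COc1cc(/C=C\C)c(cc1OC)C(O)=O | intermediate
4 | (1H-imidazol-1-yl){4,5-dimethoxy-2-[(Z)-prop-1-en-1-yl]phenyl}methanone (acyl imidazolide, not isolated) | COc1cc(/C=C\C)c(cc1OC)C(=O)n1ccnc1 | intermediate
5 | methyl 3-{4,5-dimethoxy-2-[(Z)-prop-1-en-1-yl]phenyl}-3-oxopropanoate | COC(=O)CC(=O)c1cc(OC)c(OC)cc1/C=C\C | intermediate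
6 | methyl 2-diazo-3-{4,5-dimethoxy-2-[(Z)-prop-1-en-1-yl]phenyl}-3-oxopropanoate | COC(=O)C(=[N+]=[N-])C(=O)c1cc(OC)c(OC)cc1/C=C\C | intermediate
7 | methyl (1R,1aR,6aS)-3,4-dimethoxy-1-methyl-6-oxo-1,1a-dihydrocyclopropa[a]indene-6a(6H)-carboxylate (1-methyl endo) | COc1cc2c(cc1OC)C(=O)[C@]3(C(=O)OC)[C@H](C)[C@H]23 | intermediate
8 | 2-methoxyphenyl acetate (guaiacol acetate) | COc1ccccc1OC(C)=O | starting material
9 | methyl (3R,4R)-4-(3-acetoxy-4-methoxyphenyl)-1-hydroxy-6,7-dimethoxy-3-methyl-3,4-dihydronaphthalene-2-carboxylate (enol tautomer) | COc1ccc([C@@H]2c3cc(OC)c(OC)cc3C(O)=C(C(=O)OC)[C@@H]2C)cc1OC(C)=O | intermediate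
10 | methyl (2R,3R,4R)-4-(3-acetoxy-4-methoxyphenyl)-6,7-dimethoxy-2,3-dimethyl-1-oxo-1,2,3,4-tetrahydronaphthalene-2-carboxylate | COc1ccc([C@@H]2c3cc(OC)c(OC)cc3C(=O)[C@@](C(=O)OC)(C)[C@@H]2C)cc1OC(C)=O | intermediate
11 | (2S,3R,4R)-4-(3-acetoxy-4-methoxyphenyl)-6,7-dimethoxy-2,3-dimethyl-3,4-dihydronaphthalen-1(2H)-one (O-acetyl ketone, not isolated) | COc1ccc([C@@H]2c3cc(OC)c(OC)cc3C(=O)[C@@H](C)[C@@H]2C)cc1OC(C)=O | intermediate
12 | (2S,3R,4R)-4-(3-hydroxy-4-methoxyphenyl)-6,7-dimethoxy-2,3-dimethyl-3,4-dihydronaphthalen-1(2H)-one | COc1ccc([C@@H]2c3cc(OC)c(OC)cc3C(=O)[C@@H](C)[C@@H]2C)cc1O | target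

**Step count**
Total steps: 7. Longest linear sequence: 7 (1 → 3 → 5 → 6 → 7 → 9 → 10 → 12).

**Steps most likely to fail**

Step 5 (Proposed new method). The weakly nucleophilic arene may be too slow, so that the Lewis-acid-bound cyclopropane ionises unassisted. The cation would then lose H-3 and aromatise, or be captured from the face anti to the 3-methyl group; attack at the apex carbon is a further possible leak. The fallback replaces the π-nucleophile by an aryl–copper σ-nucleophile and sets out from 7. Commercial 5-bromo-2-methoxyphenol is silylated (TBSCl, imidazole, DMF) to tert-butyl(5-bromo-2-methoxyphenoxy)dimethylsilane F1, which is converted (Mg, THF) into [3-(tert-butyldimethylsilyloxy)-4-methoxyphenyl]magnesium bromide F2. With CuBr·SMe2 (0.5 equiv per Grignard, THF, −40 → 0 °C) this is added to 7; homo-conjugate addition of organocuprates to cyclopropane-1,1-dicarbonyl compounds is established and takes place with inversion at the attacked carbon, here expected at the benzylic one. The product should be the silyl-protected enol ester F3, which is C-methylated as in step 6 to the quaternary keto ester F4 and treated as in step 7 (LiCl, wet DMSO, 150 °C; then K2CO3, MeOH, which also cleaves the aryl silyl ether). This passes through the O-silyl ketone F5 and comes back to the route at 12.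

Step 4. The acceptor/acceptor carbenoid may be discriminated poorly by the catalyst (insufficient enantioselectivity), or the catalyst may be slow enough for carbenoid dimerisation to compete. The fallback gives up catalytic asymmetric induction and sets out from 6. Rh2(esp)2 (0.5 mol%, CH2Cl2, rt) should give the racemic endo-methyl cyclopropane F6, the relative configuration being unchanged because the addition stays stereospecific. F6 is resolved by preparative SFC on a chiral stationary phase (amylose tris(3,5-dimethylphenylcarbamate)), and the (1R,1aR,6aS) enantiomer is 7, where the route is rejoined.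

Step 7. Chloride attack at the methyl ester next to the congested quaternary centre may be slow, so that retro-Claisen cleavage of the C1–C2 bond by hydroxide, or O-methylation of the liberated phenolate by methyl chloride, competes. The fallback reverses the order of decarboxylation and methylation and sets out from 9. Aqueous HCl/AcOH at 90 °C should hydrolyse the methyl ester and the aryl acetate and decarboxylate the enolisable β-keto acid to (3S,4R)-4-(3-hydroxy-4-methoxyphenyl)-6,7-dimethoxy-3-methyl-3,4-dihydronaphthalen-1(2H)-one F7. Its dianion (LDA, 2.2 equiv, THF, −78 °C) is C-methylated with MeI (1.0 equiv) at the ketone enolate, anti to the 3-methyl group (kinetic enolate alkylation, the lithium phenoxide being inert at this temperature). This gives 12 directly and bypasses steps 6 and 7.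

**Further compounds**
F1 | step 5 | tert-butyl(5-bromo-2-methoxyphenoxy)dimethylsilane | COc1ccc(Br)cc1O[Si](C)(C)C(C)(C)C
F2 | step 5 | [3-(tert-butyldimethylsilyloxy)-4-methoxyphenyl]magnesium bromide | COc1ccc([Mg]Br)cc1O[Si](C)(C)C(C)(C)C
F3 | step 5 | methyl (3R,4R)-4-[3-(tert-butyldimethylsilyloxy)-4-methoxyphenyl]-1-hydroxy-6,7-dimethoxy-3-methyl-3,4-dihydronaphthalene-2-carboxylate | COc1ccc([C@@H]2c3cc(OC)c(OC)cc3C(O)=C(C(=O)OC)[C@@H]2C)cc1O[Si](C)(C)C(C)(C)C
F4 | step 5 | methyl (2R,3R,4R)-4-[3-(tert-butyldimethylsilyloxy)-4-methoxyphenyl]-6,7-dimethoxy-2,3-dimethyl-1-oxo-1,2,3,4-tetrahydronaphthalene-2-carboxylate | COc1ccc([C@@H]2c3cc(OC)c(OC)cc3C(=O)[C@@](C(=O)OC)(C)[C@@H]2C)cc1O[Si](C)(C)C(C)(C)C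
F5 | step 5 | (2S,3R,4R)-4-[3-(tert-butyldimethylsilyloxy)-4-methoxyphenyl]-6,7-dimethoxy-2,3-dimethyl-3,4-dihydronaphthalen-1(2H)-one | COc1ccc([C@@H]2c3cc(OC)c(OC)cc3C(=O)[C@@H](C)[C@@H]2C)cc1O[Si](C)(C)C(C)(C)C
F6 | step 4 | racemic methyl (1R*,1aR*,6aS*)-3,4-dimethoxy-1-methyl-6-oxo-1,1a-dihydrocyclopropa[a]indene-6a(6H)-carboxylate | COc1cc2c(cc1OC)C(=O)[C@]3(C(=O)OC)[C@H](C)[C@H]23.COc1cc2c(cc1OC)C(=O)[C@@]3(C(=O)OC)[C@@H](C)[C@@H]23
F7 | step 7 | (3S,4R)-4-(3-hydroxy-4-methoxyphenyl)-6,7-dimethoxy-3-methyl-3,4-dihydronaphthalen-1(2H)-one | COc1ccc([C@@H]2c3cc(OC)c(OC)cc3C(=O)C[C@@H]2C)cc1O
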